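Two sinapyl alcohol units are tied to an enantiopure diol, joined and hydrated in one oxidative cascade that closes the oxolane, then corrected at one benzylic centre and released. The face selectivity of the key coupling and the kinetic 7′ configuration it gives are predictions from geometric and conformational reasoning, not from precedent or calculation.

**Plan**

Retrosynthetic cuts, in order:
- the four carbonate C–O bonds that tie O9/O9′ to a trans-cyclohexane-1,2-diol tether
- ring O–C7 (oxolane O1–C2)
- O–C7′ (O1–C5, the oxygen going back to water)
- C8–C8′ (C3–C4), which leaves two sinapyl alcohol units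

Enabling feature: both oxolane carbons next to O (C2, C5) are benzylic and para to a free phenolic OH on a 3,5-dimethoxyphenyl ring. Each is therefore a latent p-quinone methide carbon. C3–C4 links the β-carbons of two identical C6–C3 halves related by a C2 axis.

Forward order: sinapaldehyde gives O-silyl sinapyl alcohol, and two copies are hung on the diol as carbonates and desilylated. One oxidative event then makes first the 12-membered ring (C8–C8′) and then the oxolane (O–C7′, O–C7).

Stereochemistry:
- C8/C8′ come from the tether.
- C7 comes from the ring closure.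
- C7′ comes from Lewis-acid equilibration to the all-trans isomer.
- Because the tether is enantiopure, every wrong isomer is a diastereomer and can be removed by chromatography.

Methanolysis then releases the target and returns the diol.

Key step: step 6

Assumption: one antipode of the diol, not assigned in advance, is taken to favour the (8R,8′R) series, on the basis of a hand ring-closure analysis (O–C–C–O about 60°, planar Z,Z-carbonates, arylvinyl groups exo). Lignan numbering is used throughout (C7/C7′ = oxolane C2/C5, C8/C8′ = C3/C4, C9/C9′ = CH2O).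

**Route**

Step 1
Reactants: 1 sinapaldehyde, (E)-3-(4-hydroxy-3,5-dimethoxyphenyl)prop-2-enal
Product: 2 4-O-TBS-sinapaldehyde
Conditions: TBSCl (1.2 equiv), imidazole (2.5 equiv), DMF, rt
Reagents that add atoms: tert-butyldimethylsilyl chloride, CC(C)(C)[Si](C)(C)Cl
Why: Standard silyl ether formation masks the only acidic OH so that the later acyl-transfer steps meet a single nucleophile, and the aryl silyl ether can later be removed with buffered fluoride without touching carbonates.

Step 2
Reactants: 2 4-O-TBS-sinapaldehyde
Product: 3 4-O-TBS-sinapyl alcohol, (E)-configured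
Conditions: NaBH4, MeOH–THF, 0 °C
Reagents that add atoms: none
Why: Borohydride 1,2-reduction of a cinnamaldehyde should give the primary allylic alcohol with the E-alkene and the aryl silyl ether untouched.

Step 3
Reactants: 4 trans-cyclohexane-1,2-diol, in the antipode that leads to the (8R,8′R) series
Product: 5 trans-cyclohexane-1,2-diyl bis(4-nitrophenyl carbonate)
Conditions: 4-nitrophenyl chloroformate (2.5 equiv), pyridine, CH2Cl2, 0 °C to rt
Reagents that add atoms: 4-nitrophenyl chloroformate, O=C(Cl)Oc1ccc(cc1)[N+](=O)[O-]
Why: Chloroformate O-acylation activates both hydroxyls without touching the two C–O stereocentres, and excess reagent should outrun closure of the mono-acylated diol to the strained trans-fused cyclic carbonate.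

Step 4
Reactants: 5 trans-cyclohexane-1,2-diyl bis(4-nitrophenyl carbonate); 3 4-O-TBS-sinapyl alcohol (2.1 equiv)
Product: 6 trans-cyclohexane-1,2-diyl bis[(E)-4-O-TBS-sinapyl carbonate]
Conditions: DMAP (0.2 equiv), iPr2NEt (2.5 equiv), CH2Cl2, rt
Reagents that add atoms: none
Why: In a DMAP-catalysed acyl transfer (mixed-carbonate interchange) the unhindered primary allylic OH displaces 4-nitrophenoxide from each activated carbonate, which hangs both monomers on the C2-symmetric tether.

Step 5
Reactants: 6 trans-cyclohexane-1,2-diyl bis[(E)-4-O-TBS-sinapyl carbonate]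
Product: 7 trans-cyclohexane-1,2-diyl bis[(E)-sinapyl carbonate], both phenols free
Conditions: TBAF (2.2 equiv), AcOH (2.6 equiv), THF, 0 °C
Reagents that add atoms: none
Why: Fluoride desilylation of aryl silyl ethers is fast, and the acetic acid buffer keeps the liberated phenols protonated, which should suppress the phenoxide-driven 1,8-elimination of the p-hydroxycinnamyl carbonates.

Step 6
Reactants: 7 trans-cyclohexane-1,2-diyl bis[(E)-sinapyl carbonate]
Product: 10 (7S,8R,8′R,7′R)-macrocyclic tetrahydrofuran bis-carbonate, via bis-quinone methide 8 (not isolated), via hydroxy quinone methide 9 (not isolated)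
Conditions: laccase (Trametes versicolor, cat.), O2 (air), MeCN–NaOAc buffer pH 5 (3:7), 7 added by syringe pump (≤0.5 mM), 25 °C
Reagents that add atoms: water, O
Why: Proposed new method: laccase/O2 removes H• from both syringyl OH groups of 7, the two phenoxyl radicals (spin at C8 and C8′, ring positions 3 and 5 blocked by OMe) recombine C8–C8′ inside the tether to give bis-quinone methide 8, water adds at C7′ to give 9, and the new C7′–OH then adds to C7 of the remaining quinone methide, which forms the O–C7 bond, closes the tetrahydrofuran and rearomatises the second ring. The closest known reaction types are the laccase- or peroxidase-mediated β–β dehydrodimerisation of sinapyl alcohol and of its γ-O-acyl esters (the latter end as 2,5-diaryltetrahydrofurans through the same water capture) and the diol-templated intramolecular oxidative coupling of vicinal digalloyl esters; new here is that a chiral tether makes the β–β coupling intramolecular and face-selective. Ring closures: the 12-membered bis-carbonate ring forms by a radical–radical recombination that is exo to both C7=C8 units, and the oxolane forms by a 5-exo-trig oxa-1,6-addition. C8 and C8′ are set by the tether: in the required antipode, the diequatorial chair fixes O–C–C–O at about 60°, the planar Z,Z-carbonate arms run side by side, and with both arylvinyl groups pointing away from the forming ring only Si,Si bonding leaves a staggered C8–C9 and a near-anti C9–C8–C8′–C9′ torsion (8R,8′R), whereas Re,Re bonding needs nearly eclipsed ones. C7 is set in the closure, because with H8 eclipsing the quinone methide (A1,3 strain) the oxygen tethered through C8′ can only reach the C8′-side face, which puts the aryl group trans to C9 (7S); C7′ is set by free water, which should take the open face anti to C8 and so give the 7′,8′-cis (7′R) centre that step 7 corrects. The step needs β–β coupling over β–O–4 and intermolecular coupling (secured by the tether, the blocked 3,5-positions and high dilution) and water capture over O9 capture or C8–H tautomerisation (secured by the acylated O9/O9′ and the alcohol oxidation level of C9).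

Step 7
Reactants: 10 (7S,8R,8′R,7′R)-macrocyclic tetrahydrofuran bis-carbonate
Product: 11 (7S,8R,8′R,7′S)-macrocyclic tetrahydrofuran bis-carbonate, all-trans and C2-symmetric
Conditions: BF3·OEt2 (0.2 equiv), CH2Cl2, −20 to 0 °C
Reagents that add atoms: none
Why: This is the known Lewis-acid epimerisation of 2-aryltetrahydrofuran lignans, in which BF3 reversibly ionises the p-hydroxybenzylic C–O bonds (SN1 ring opening and 5-exo re-closure), so the 7′,8′-cis isomer should drain into the all-trans thermodynamic isomer (7′R to 7′S) while C8/C8′ stay untouched and the O9/O9′ carbonates keep the furofuran pathway closed.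

Step 8
Reactants: 11 (7S,8R,8′R,7′S)-macrocyclic tetrahydrofuran bis-carbonate
Product: 12 huazhongilexin, [(2S,3R,4R,5S)-2,5-bis(4-hydroxy-3,5-dimethoxyphenyl)oxolane-3,4-diyl]dimethanol
Conditions: K2CO3 (cat.), MeOH, Ar, 0 °C to rt; then Amberlite IR-120 (H+)
Reagents that add atoms: none
Why: Base-catalysed transesterification (carbonate methanolysis) frees both primary alcohols without touching any stereocentre, returns the chiral diol, and avoids acid, which would turn the free diol into the furofuran.

**Compound list**

1 | sinapaldehyde, (E)-3-(4-hydroxy-3,5-dimethoxyphenyl)prop-2-enal | COc1cc(/C=C/C=O)cc(OC)c1O | starting material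
2 | 4-O-TBS-sinapaldehyde | COc1cc(/C=C/C=O)cc(OC)c1O[Si](C)(C)C(C)(C)C | intermediate
3 | 4-O-TBS-sinapyl alcohol | COc1cc(/C=C/CO)cc(OC)c1O[Si](C)(C)C(C)(C)C | intermediate
4 | trans-cyclohexane-1,2-diol (one enantiomer; the structures do not show its hand) | OC1CCCCC1O | starting material
5 | trans-cyclohexane-1,2-diyl bis(4-nitrophenyl carbonate) | O=C(Oc1ccc(cc1)[N+](=O)[O-])OC2CCCCC2OC(=O)Oc3ccc(cc3)[N+](=O)[O-] | intermediate
6 | trans-cyclohexane-1,2-diyl bis[(E)-4-O-TBS-sinapyl carbonate] | COc1cc(/C=C/COC(=O)OC2CCCCC2OC(=O)OC/C=C/c3cc(OC)c(O[Si](C)(C)C(C)(C)C)c(OC)c3)cc(OC)c1O[Si](C)(C)C(C)(C)C | intermediate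
7 | trans-cyclohexane-1,2-diyl bis[(E)-sinapyl carbonate] | COc1cc(/C=C/COC(=O)OC2CCCCC2OC(=O)OC/C=C/c3cc(OC)c(O)c(OC)c3)cc(OC)c1O | intermediate
8 | (8R,8′R)-12-membered bis-carbonate bis(p-quinone methide) | O=C1C(OC)=CC(=C[C@H]2COC(=O)OC3CCCCC3OC(=O)OC[C@@H]2C=C4C=C(OC)C(=O)C(OC)=C4)C=C1OC | intermediate
9 | (8R,8′R,7′R)-7′-hydroxy mono(p-quinone methide) macrocycle | O=C1C(OC)=CC(=C[C@H]2COC(=O)OC3CCCCC3OC(=O)OC[C@@H]2[C@@H](O)c4cc(OC)c(O)c(OC)c4)C=C1OC | intermediate
10 | (7S,8R,8′R,7′R)-macrocyclic tetrahydrofuran bis-carbonate (7,8-trans, 8,8′-trans, 7′,8′-cis) | COc1cc([C@H]2O[C@@H](c3cc(OC)c(O)c(OC)c3)[C@H]4COC(=O)OC5CCCCC5OC(=O)OC[C@H]24)cc(OC)c1O | intermediate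
11 | (7S,8R,8′R,7′S)-macrocyclic tetrahydrofuran bis-carbonate (all-trans) | COc1cc([C@H]2O[C@H](c3cc(OC)c(O)c(OC)c3)[C@H]4COC(=O)OC5CCCCC5OC(=O)OC[C@H]24)cc(OC)c1O | intermediate
12 | huazhongilexin | COc1cc([C@H]2O[C@H](c3cc(OC)c(O)c(OC)c3)[C@@H](CO)[C@@H]2CO)cc(OC)c1O | target

**Step count**

Total step count: 8.
Longest linear sequence: 7 (steps 1, 2, 4, 5, 6, 7, 8).

**Steps most likely to fail**

1. Step 6.
What may go wrong: the two radical termini may fail to recombine inside the tether, giving oligomers through intermolecular β–β or β–O–4 coupling. The face selectivity at C8/C8′ may also be poor.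
Fallback (known chemistry), setting out from 3:
   - Acetylation (Ac2O, pyridine) gives 4-O-TBS-sinapyl acetate F1.
   - Buffered TBAF gives sinapyl acetate F2.
   - The established intermolecular laccase or peroxidase dehydrodimerisation of this γ-acylated monolignol in aqueous buffer gives the racemic 2,5-diaryl-3,4-bis(acetoxymethyl)tetrahydrofurans, expected mainly as the 7′-epi diacetate F3.
   - BF3·OEt2 equilibration gives the racemic all-trans diacetate.
   - Preparative HPLC on a chiral phase splits this into the (7S,8R,8′R,7′S)-diacetate F4 and its mirror image F5.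
   - K2CO3/MeOH on F4 rejoins the route at 12.

2. Step 7.
What may go wrong: the benzylic cation may be captured by C2/C6 of the neighbouring syringyl ring (aryltetralin formation). The macrocycle may also shift the equilibrium position unfavourably.
Fallback, setting out from 10: the C–O bond is ionised as an anion instead of a cation.
   - Mild base (DBU, MeCN, gentle warming) makes the phenoxide, which expels the ring alkoxide by retro-oxa-1,6-addition.
   - This gives the (7S,8R,8′R)-7-hydroxy quinone methide F6, in which no cation is present for Friedel–Crafts capture.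
   - F6 re-closes from the C8′-side face and rejoins the route at 11.
   - Base-mediated C7 epimerisation through quinone methides is known for phenolic 7-oxygenated lignans.

3. Step 3.
What may go wrong: the mono-activated diol may close to the cyclic carbonate, or the second, more hindered acylation may stall.
Fallback, setting out from 3 and 4: the polarity of the tether assembly is reversed.
   - 4-Nitrophenyl chloroformate/pyridine on 3 gives 4-O-TBS-sinapyl 4-nitrophenyl carbonate F7.
   - Two equivalents of F7 acylate diol 4 (DMAP, iPr2NEt, CH2Cl2), rejoining the route at 6.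

Further compounds
F1 | step 6 | 4-O-TBS-sinapyl acetate | COc1cc(/C=C/COC(C)=O)cc(OC)c1O[Si](C)(C)C(C)(C)C
F2 | step 6 | sinapyl acetate | COc1cc(/C=C/COC(C)=O)cc(OC)c1O
F3 | step 6 | racemic 7′-epi tetrahydrofuran diacetate (one enantiomer drawn) | COc1cc([C@H]2O[C@@H](c3cc(OC)c(O)c(OC)c3)[C@@H](COC(C)=O)[C@@H]2COC(C)=O)cc(OC)c1O
F4 | step 6 | (7S,8R,8′R,7′S)-all-trans tetrahydrofuran diacetate | COc1cc([C@H]2O[C@H](c3cc(OC)c(O)c(OC)c3)[C@@H](COC(C)=O)[C@@H]2COC(C)=O)cc(OC)c1O
F5 | step 6 | (7R,8S,8′S,7′R)-all-trans tetrahydrofuran diacetate | COc1cc([C@@H]2O[C@@H](c3cc(OC)c(O)c(OC)c3)[C@H](COC(C)=O)[C@H]2COC(C)=O)cc(OC)c1O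
F6 | step 7 | (7S,8R,8′R)-7-hydroxy quinone methide macrocycle | O=C1C(OC)=CC(=C[C@H]2COC(=O)OC3CCCCC3OC(=O)OC[C@@H]2[C@H](O)c4cc(OC)c(O)c(OC)c4)C=C1OC
F7 | step 3 | 4-O-TBS-sinapyl 4-nitrophenyl carbonate | COc1cc(/C=C/COC(=O)Oc2ccc(cc2)[N+](=O)[O-])cc(OC)c1O[Si](C)(C)C(C)(C)C
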